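The route reads the cis-fused α-methylene-γ-butyrolactone (ring O–C6–C7–C11–C12, germacrane numbering) as a 2-methylidenecyclobutanone that has taken up one oxygen atom. The key step joins two fragments. A (Z)-iodovinylketene, released from a diazoketone by Wolff rearrangement, adds across the substituted π bond of a terminal allene that already carries the epoxide, C8 and the complete ester side chain. This [2+2] cycloaddition forms C11–C12 and C6–C7 together and sets C6 and C7. It exploits the allylic C6, the exocyclic C11=C13 methylene and the cis ring fusion. Baeyer–Villiger oxygen insertion and Nozaki–Hiyama–Kishi closure of the ten-membered ring at C3–C4 complete the skeleton.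

Key step: step 18

Numbering used for all intermediates (germacrane):
- C1 and C10 are the epoxide carbons; C10 bears the methyl group.
- C2 is CH2 and C3 is the carbinol carbon.
- C4=C5 is the ring alkene; C4 bears the methyl group.
- C6 is the lactone O–CH and C7 is the ring-fusion CH next to C11.
- C8 is the acyloxy CH and C9 is CH2.
- C11=C13 is the exocyclic methylene and C12 is the lactone carbonyl.

Assumption: the SMILES string is taken literally, which means H6 and H7 cis on the lactone ring, descriptors 1R,3S,6S,7R,8R,10R and 4Z, a (2E)-enoate and a (2S)-butanoate in the side chain.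

Step 1
Reactants: 1 3-(trimethylsilyl)prop-2-ynal; 2 allenylboronic acid pinacol ester
Product: 3 (3R)-1-(trimethylsilyl)hexa-1,5-diyn-3-ol
Conditions: (R)-TRIP [(R)-3,3′-bis(2,4,6-triisopropylphenyl)-1,1′-binaphthyl-2,2′-diyl hydrogen phosphate, 10 mol %], 4 Å molecular sieves, toluene, −20 °C; aqueous work-up
Reagents that add atoms: none
Why: Chiral-phosphoric-acid-catalysed asymmetric propargylboration, in which the allenylboronate reacts through a closed six-membered SE2′ transition state and the chosen catalyst enantiomer directs it to the Re face of the ynal, setting C8 as R and leaving one free and one silyl-capped alkyne.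

Step 2
Reactants: 3 (3R)-1-(trimethylsilyl)hexa-1,5-diyn-3-ol
Product: 5 (3E,6R)-4-methyl-8-(trimethylsilyl)oct-3-en-7-yne-1,6-diol, via alkenylalane 4 (not isolated)
Conditions: Me3Al (3.5 equiv), Cp2ZrCl2 (0.25 equiv), CH2Cl2, 0 °C to rt; volatiles removed; n-BuLi, hexane–THF, −78 °C; ethylene oxide, −78 to 0 °C; aq. potassium sodium tartrate
Reagents that add atoms: trimethylaluminium C[Al](C)C; ethylene oxide C1CO1
Why: Negishi zirconium-catalysed carboalumination adds methyl and aluminium syn across the terminal alkyne only (the silyl-capped, alkoxide-flanked alkyne reacts much more slowly), and the derived lithium alanate opens ethylene oxide with retention, so the E-configured C1=C10 alkene and the C2–C3 unit arise in one flask.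

Step 3
Reactants: 5 (3E,6R)-4-methyl-8-(trimethylsilyl)oct-3-en-7-yne-1,6-diol
Product: 6 (3E,6R)-4-methyloct-3-en-7-yne-1,6-diol
Conditions: K2CO3 (0.2 equiv), MeOH, rt
Reagents that add atoms: none
Why: Base-catalysed protodesilylation (methanolysis) of the alkynylsilane, which touches neither the alkene nor C8.

Step 4
Reactants: 6 (3E,6R)-4-methyloct-3-en-7-yne-1,6-diol
Product: 7 (3E,6R)-4-methylnona-3,7,8-triene-1,6-diol
Conditions: (CH2O)n (2.5 equiv), CuI (0.5 equiv), Cy2NH (1.8 equiv), 1,4-dioxane, reflux
Reagents that add atoms: paraformaldehyde (as formaldehyde) C=O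
Why: Crabbé homologation (aminomethylation of the terminal alkyne mediated by monovalent copper, then 1,5-hydride transfer with loss of an imine) turns the ethynyl carbinol into the terminal allene C7=C11=C13 without touching the C8–O bond, so C8 stays R.

Step 5
Reactants: 7 (3E,6R)-4-methylnona-3,7,8-triene-1,6-diol
Product: 8 (4R,6E)-6-methyl-9-(triethylsilyloxy)nona-1,2,6-trien-4-ol
Conditions: TESCl (1.05 equiv), imidazole, CH2Cl2, −40 °C
Reagents that add atoms: chlorotriethylsilane CC[Si](Cl)(CC)CC
Why: Selective silyl ether formation, because the unhindered primary C3 hydroxyl reacts far faster at low temperature than the secondary allenyl carbinol, which stays free for step 14.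

Step 6
Reactants: 8 (4R,6E)-6-methyl-9-(triethylsilyloxy)nona-1,2,6-trien-4-ol
Product: 9 (2R)-1-{(2R,3R)-2-methyl-3-[2-(triethylsilyloxy)ethyl]oxiran-2-yl}penta-3,4-dien-2-ol
Conditions: D-fructose-derived Shi ketone (1,2:4,5-di-O-isopropylidene-β-D-erythro-2,3-hexodiulo-2,6-pyranose, 0.3 equiv), KHSO5 (as 2KHSO5·KHSO4·K2SO4), K2CO3, Bu4NHSO4, MeCN–dimethoxymethane / aq. Na2B4O7–Na2EDTA buffer, 0 °C
Reagents that add atoms: potassium peroxymonosulfate [K+].[O-]S(=O)(=O)OO
Why: Shi asymmetric epoxidation, in which the chiral dioxirane attacks the electron-rich trisubstituted E-alkene through a spiro transition state on the face that gives the (R,R)-epoxide (C1 R, C10 R), faster than it attacks the less nucleophilic monosubstituted allene.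

Step 7
Reactants: 10 (4R)-4-benzyl-1,3-oxazolidin-2-one; 11 butanoyl chloride
Product: 12 (4R)-4-benzyl-3-butanoyl-1,3-oxazolidin-2-one
Conditions: n-BuLi, THF, −78 °C; then 11, −78 to 0 °C
Reagents that add atoms: none
Why: N-acylation of the lithiated oxazolidinone, the standard entry to an Evans imide.

Step 8
Reactants: 12 (4R)-4-benzyl-3-butanoyl-1,3-oxazolidin-2-one
Product: 13 (4R)-4-benzyl-3-[(2S)-2-(hydroxymethyl)butanoyl]-1,3-oxazolidin-2-one
Conditions: TiCl4, iPr2NEt, CH2Cl2, 0 °C; 1,3,5-trioxane, TiCl4, 0 °C; aq. NH4Cl
Reagents that add atoms: 1,3,5-trioxane C1OCOCO1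
Why: Evans auxiliary-controlled hydroxymethylation (aldol-type reaction of the chelated Z titanium enolate with activated formaldehyde), in which the electrophile enters opposite to the benzyl group and sets the side-chain stereocentre as S.

Step 9
Reactants: 13 (4R)-4-benzyl-3-[(2S)-2-(hydroxymethyl)butanoyl]-1,3-oxazolidin-2-one
Product: 14 (4R)-4-benzyl-3-{(2S)-2-[(tert-butyldimethylsilyloxy)methyl]butanoyl}-1,3-oxazolidin-2-one
Conditions: TBSCl, imidazole, DMF, rt
Reagents that add atoms: tert-butylchlorodimethylsilane CC(C)(C)[Si](C)(C)Cl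
Why: Standard silyl ether protection of the primary alcohol, which also blocks retro-aldol loss of formaldehyde in the next step.

Step 10
Reactants: 14 (4R)-4-benzyl-3-{(2S)-2-[(tert-butyldimethylsilyloxy)methyl]butanoyl}-1,3-oxazolidin-2-one
Product: 16 (2S)-2-[(tert-butyldimethylsilyloxy)methyl]butanoic acid, via peroxy acid 15 (not isolated)
Conditions: LiOH, H2O2, THF–H2O, 0 °C; Na2SO3; HCl to pH 3
Reagents that add atoms: hydrogen peroxide OO
Why: Hydroperoxide-mediated cleavage of the Evans imide at the exocyclic carbonyl followed by sulfite reduction, a non-epimerising hydrolysis that returns the auxiliary.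

Step 11
Reactants: 17 tert-butyl acrylate; 18 acetaldehyde
Product: 19 tert-butyl 3-hydroxy-2-methylidenebutanoate (racemic)
Conditions: DABCO (0.3 equiv), 1,4-dioxane–H2O, rt
Reagents that add atoms: none
Why: Morita–Baylis–Hillman reaction, whose racemic carbinol centre is of no consequence because it is erased in step 12.

Step 12
Reactants: 16 (2S)-2-[(tert-butyldimethylsilyloxy)methyl]butanoic acid; 19 tert-butyl 3-hydroxy-2-methylidenebutanoate
Product: 20 tert-butyl (2E)-2-({(2S)-2-[(tert-butyldimethylsilyloxy)methyl]butanoyloxy}methyl)but-2-enoate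
Conditions: PPh3, DIAD, THF, −40 to 0 °C
Reagents that add atoms: none
Why: Mitsunobu reaction in its SN2′ mode, in which the carboxylate attacks the unhindered methylene terminus of the activated Baylis–Hillman alcohol and allylic strain in the transition state places the methyl group trans to the ester, giving the E-alkene.

Step 13
Reactants: 20 tert-butyl (2E)-2-({(2S)-2-[(tert-butyldimethylsilyloxy)methyl]butanoyloxy}methyl)but-2-enoate
Product: 21 (2E)-2-({(2S)-2-[(tert-butyldimethylsilyloxy)methyl]butanoyloxy}methyl)but-2-enoic acid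
Conditions: TMSOTf, 2,6-lutidine, CH2Cl2, 0 °C; pH 5 buffer
Reagents that add atoms: none
Why: Silyl-triflate-promoted cleavage of the tert-butyl ester (loss of isobutene, hydrolysis of the silyl ester on work-up), a buffered method that spares the primary TBS ether and the allylic acyloxy group.

Step 14
Reactants: 9 (2R)-1-{(2R,3R)-2-methyl-3-[2-(triethylsilyloxy)ethyl]oxiran-2-yl}penta-3,4-dien-2-ol; 21 (2E)-2-({(2S)-2-[(tert-butyldimethylsilyloxy)methyl]butanoyloxy}methyl)but-2-enoic acid
Product: 22 allene ester, the C8 ester of alcohol 9 with acid 21 (8R retained)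
Conditions: EDC·HCl, DMAP (0.1 equiv), CH2Cl2, 0 °C to rt
Reagents that add atoms: none
Why: Steglich-type carbodiimide esterification at the acyl carbon, so C8 keeps its configuration, while little DMAP and low temperature avoid displacement of the allylic acyloxy group.

Step 15
Reactants: 23 but-2-ynoic acid
Product: 24 (2Z)-3-iodobut-2-enoic acid
Conditions: NaI, AcOH, 110 °C
Reagents that add atoms: sodium iodide [Na+].[I-]
Why: Conjugate hydroiodination of an alkynoic acid, a net anti addition of HI that places iodine cis to the carboxyl group and thereby fixes the later Z geometry of C4=C5.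

Step 16
Reactants: 24 (2Z)-3-iodobut-2-enoic acid
Product: 25 (2Z)-3-iodobut-2-enoyl chloride
Conditions: (COCl)2, DMF (cat.), CH2Cl2, 0 °C to rt
Reagents that add atoms: oxalyl chloride O=C(Cl)C(=O)Cl
Why: Acid chloride formation through Vilsmeier-type activation under cold conditions, which keeps the alkene geometry.

Step 17
Reactants: 25 (2Z)-3-iodobut-2-enoyl chloride
Product: 26 (3Z)-1-diazo-4-iodopent-3-en-2-one
Conditions: CH2N2 (3 equiv), Et2O, 0 °C
Reagents that add atoms: diazomethane C=[N+]=[N-]
Why: Acylation of diazomethane (first stage of the Arndt–Eistert sequence), in which excess diazomethane scavenges HCl and the trisubstituted β-iodoalkene is too hindered for dipolar cycloaddition.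

Step 18
Reactants: 22 allene ester; 26 (3Z)-1-diazo-4-iodopent-3-en-2-one
Product: 28 cis-cyclobutanone (2R,3R)-2-[(1Z)-2-iodoprop-1-enyl]-4-methylidenecyclobutan-1-one bearing at ring carbon 3 (C7) the C8–C3 chain of 22, via vinylketene 27 (not isolated)
Conditions: 26 (3 equiv, added over 10 h) to 22 (0.3 M), toluene, 405 nm LED, 20 °C, argon
Reagents that add atoms: none
Why: Irradiation expels N2 from 26 and the iodoalkenyl group shifts (Wolff rearrangement) to give vinylketene 27, whose electrophilic C12 attacks the central allene carbon C11 while C6 closes on C7 in one asynchronous, orthogonal [2+2] cycloaddition. The closest known reaction types are the ketene–allene cycloaddition to 2-alkylidenecyclobutanones and the [2+2] trapping of photochemically generated vinylketenes. The only ring closed is the cyclobutanone (C12–C6–C7–C11), formed intermolecularly by cycloaddition with C11–C12 bonding running ahead of C6–C7. C6 is set by the usual contrasteric course of aldoketene cycloadditions, in which the ketene approaches with its hydrogen edge toward the allene so that the iodopropenyl group finishes cis to the C8 chain. C7 is set by the C8 stereocentre, because in the reactive conformer C8–C9 stands anti to the incoming ketene, the electron-withdrawing C8–O bond lies in the nodal plane pointing away from C11 and H8 points inside, which exposes the face that gives 7R. The ketene must choose C7=C11 over C11=C13 and over every other π bond, which is secured because positive charge builds at secondary C7 rather than primary C13, the C1–C10 alkene is already an epoxide, both enoate alkenes are electron-poor, iodine rather than a C–H-bearing carbon occupies the Z position so that no 1,5-hydrogen shift drains the ketene, and the base-free conditions keep the acidic C6–H from epimerising.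

Step 19
Reactants: 28 cis-cyclobutanone
Product: 29 cis-lactone (4R,5R)-5-[(1Z)-2-iodoprop-1-enyl]-3-methylideneoxolan-2-one bearing at ring carbon 4 (C7) the C8–C3 chain of 22
Conditions: mCPBA, CH2Cl2 / aq. pH 7 phosphate buffer, 0 °C
Reagents that add atoms: 3-chloroperoxybenzoic acid OOC(=O)c1cccc(Cl)c1
Why: Baeyer–Villiger oxidation driven by release of four-ring strain, in which the secondary allylic C6 migrates in preference to the sp2 carbon C11 and with retention, so one oxygen atom enters between C12 and C6 and the cis relation of C6 and C7 is kept.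

Step 20
Reactants: 29 cis-lactone
Product: 30 primary alcohol (29 with free C3–OH)
Conditions: HF·pyridine, pyridine, THF, 0 °C
Reagents that add atoms: none
Why: Fluoride-mediated desilylation that is selective on steric grounds, because the primary TES ether is cleaved much faster than the primary TBS ether and the pyridine buffer protects the epoxide.

Step 21
Reactants: 30 primary alcohol
Product: 31 β,γ-epoxy aldehyde (C3 aldehyde)
Conditions: Dess–Martin periodinane, pyridine, CH2Cl2, 0 °C; used without chromatography
Reagents that add atoms: none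
Why: Dess–Martin oxidation under near-neutral conditions, chosen so that the aldehyde is not enolised toward opening of the neighbouring epoxide.

Step 22
Reactants: 31 β,γ-epoxy aldehyde
Product: 32 ten-membered (3S)-allylic alcohol, the side-chain TBS ether of the target
Conditions: CrCl2 (10 equiv), NiCl2 (0.1 equiv), DMSO–THF, rt, 31 added by syringe pump (final 2 mM)
Reagents that add atoms: none
Why: Nozaki–Hiyama–Kishi macrocyclisation, in which zerovalent nickel inserts into the C4–I bond with retention of the Z geometry, transmetalation to trivalent chromium gives a chemoselective alkenyl nucleophile that tolerates esters, lactone and epoxide, and addition to the aldehyde conformer whose oxygen points to the outside of the forming ring, with the chromium alkoxide pseudo-equatorial, is expected to set C3 as S.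

Step 23
Reactants: 32 ten-membered (3S)-allylic alcohol
Product: 33 target CNP0156402.1
Conditions: Et3N·3HF, MeCN, rt
Reagents that add atoms: none
Why: Mild, nearly neutral fluoride desilylation of the primary TBS ether, which avoids both acid-induced transannular opening of the epoxide by the C3 hydroxyl and base-induced addition to the methylene lactone.

Compound list
1 | 3-(trimethylsilyl)prop-2-ynal | C[Si](C)(C)C#CC=O | starting material
2 | allenylboronic acid pinacol ester | C=C=CB1OC(C)(C)C(C)(C)O1 | starting material
3 | (3R)-1-(trimethylsilyl)hexa-1,5-diyn-3-ol | C#CC[C@@H](O)C#C[Si](C)(C)C | intermediate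
4 | (E)-alkenyl(dimethyl)alane, dimethylaluminium alkoxide at C8 | C[Al](C)/C=C(\C)C[C@@H](O[Al](C)C)C#C[Si](C)(C)C | intermediate
5 | (3E,6R)-4-methyl-8-(trimethylsilyl)oct-3-en-7-yne-1,6-diol | OCC/C=C(\C)C[C@@H](O)C#C[Si](C)(C)C | intermediate
6 | (3E,6R)-4-methyloct-3-en-7-yne-1,6-diol | OCC/C=C(\C)C[C@@H](O)C#C | intermediate
7 | (3E,6R)-4-methylnona-3,7,8-triene-1,6-diol | OCC/C=C(\C)C[C@@H](O)C=C=C | intermediate
8 | (4R,6E)-6-methyl-9-(triethylsilyloxy)nona-1,2,6-trien-4-ol | CC[Si](CC)(CC)OCC/C=C(\C)C[C@@H](O)C=C=C | intermediate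
9 | (2R)-1-{(2R,3R)-2-methyl-3-[2-(triethylsilyloxy)ethyl]oxiran-2-yl}penta-3,4-dien-2-ol | CC[Si](CC)(CC)OCC[C@H]1O[C@]1(C)C[C@@H](O)C=C=C | intermediate
10 | (4R)-4-benzyl-1,3-oxazolidin-2-one | O=C1N[C@H](Cc2ccccc2)CO1 | starting material
11 | butanoyl chloride | CCCC(=O)Cl | starting material
12 | (4R)-4-benzyl-3-butanoyl-1,3-oxazolidin-2-one | CCCC(=O)N1[C@H](Cc2ccccc2)COC1=O | intermediate
13 | (4R)-4-benzyl-3-[(2S)-2-(hydroxymethyl)butanoyl]-1,3-oxazolidin-2-one | CC[C@@H](CO)C(=O)N1[C@H](Cc2ccccc2)COC1=O | intermediate
14 | (4R)-4-benzyl-3-{(2S)-2-[(tert-butyldimethylsilyloxy)methyl]butanoyl}-1,3-oxazolidin-2-one | CC[C@@H](CO[Si](C)(C)C(C)(C)C)C(=O)N1[C@H](Cc2ccccc2)COC1=O | intermediate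
15 | (2S)-2-[(tert-butyldimethylsilyloxy)methyl]butaneperoxoic acid | CC[C@@H](CO[Si](C)(C)C(C)(C)C)C(=O)OO | intermediate
16 | (2S)-2-[(tert-butyldimethylsilyloxy)methyl]butanoic acid | CC[C@@H](CO[Si](C)(C)C(C)(C)C)C(=O)O | intermediate
17 | tert-butyl acrylate | C=CC(=O)OC(C)(C)C | starting material
18 | acetaldehyde | CC=O | starting material
19 | tert-butyl 3-hydroxy-2-methylidenebutanoate (racemic) | CC(O)C(=C)C(=O)OC(C)(C)C | intermediate
20 | tert-butyl (2E)-2-({(2S)-2-[(tert-butyldimethylsilyloxy)methyl]butanoyloxy}methyl)but-2-enoate | CC(C)(C)OC(=O)/C(=C/C)COC(=O)[C@@H](CC)CO[Si](C)(C)C(C)(C)C | intermediate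
21 | (2E)-2-({(2S)-2-[(tert-butyldimethylsilyloxy)methyl]butanoyloxy}methyl)but-2-enoic acid | OC(=O)/C(=C/C)COC(=O)[C@@H](CC)CO[Si](C)(C)C(C)(C)C | intermediate
22 | allene ester: (2R)-1-{(2R,3R)-2-methyl-3-[2-(triethylsilyloxy)ethyl]oxiran-2-yl}penta-3,4-dien-2-yl ester of acid 21 | CC[Si](CC)(CC)OCC[C@H]1O[C@]1(C)C[C@@H](OC(=O)/C(=C/C)COC(=O)[C@@H](CC)CO[Si](C)(C)C(C)(C)C)C=C=C | intermediate
23 | but-2-ynoic acid | CC#CC(=O)O | starting material
24 | (2Z)-3-iodobut-2-enoic acid | C/C(I)=C/C(=O)O | intermediate
25 | (2Z)-3-iodobut-2-enoyl chloride | C/C(I)=C/C(=O)Cl | intermediate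
26 | (3Z)-1-diazo-4-iodopent-3-en-2-one | C/C(I)=C/C(=O)C=[N+]=[N-] | intermediate
27 | (3Z)-4-iodopenta-1,3-dien-1-one (vinylketene) | C/C(I)=C/C=C=O | intermediate
28 | cis-cyclobutanone (C6 R, C7 R, C8 R, C10 R, C1 R) | C=C1C(=O)[C@@H](/C=C(/C)I)[C@H]1[C@H](OC(=O)/C(=C/C)COC(=O)[C@@H](CC)CO[Si](C)(C)C(C)(C)C)C[C@@]2(C)O[C@@H]2CCO[Si](CC)(CC)CC | intermediate
29 | cis-α-methylene-γ-butyrolactone with (Z)-iodopropenyl group at C6 and TES ether at C3–O | C=C1C(=O)O[C@@H](/C=C(/C)I)[C@H]1[C@H](OC(=O)/C(=C/C)COC(=O)[C@@H](CC)CO[Si](C)(C)C(C)(C)C)C[C@@]2(C)O[C@@H]2CCO[Si](CC)(CC)CC | intermediate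
30 | primary alcohol (free C3–OH) | C=C1C(=O)O[C@@H](/C=C(/C)I)[C@H]1[C@H](OC(=O)/C(=C/C)COC(=O)[C@@H](CC)CO[Si](C)(C)C(C)(C)C)C[C@@]2(C)O[C@@H]2CCO | intermediate
31 | β,γ-epoxy aldehyde (C3 aldehyde) | C=C1C(=O)O[C@@H](/C=C(/C)I)[C@H]1[C@H](OC(=O)/C(=C/C)COC(=O)[C@@H](CC)CO[Si](C)(C)C(C)(C)C)C[C@@]2(C)O[C@@H]2CC=O | intermediate
32 | ten-membered (3S)-allylic alcohol, side-chain TBS ether of the target | C=C1C(=O)O[C@H]2/C=C(/C)[C@@H](O)C[C@H]3O[C@]3(C)C[C@@H](OC(=O)/C(=C/C)COC(=O)[C@@H](CC)CO[Si](C)(C)C(C)(C)C)[C@@H]12 | intermediate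
33 | CNP0156402.1 | C=C1C(=O)O[C@H]2/C=C(/C)[C@@H](O)C[C@H]3O[C@]3(C)C[C@@H](OC(=O)/C(=C/C)COC(=O)[C@@H](CC)CO)[C@@H]12 | target

Total step count: 23.
Longest linear sequence: 13 steps (steps 1–6, 14, 18–23). The side-chain branch (steps 7–10, 12–14, 18–23) is equally long.

Steps most likely to fail

1. Step 18.
- What may go wrong: the ketene may be captured too slowly and oligomerise. It may close onto the terminal carbon C13. Above all, it may add to the wrong face of the C7=C11 bond, because one neighbouring stereocentre is the only steering element.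
- Fallback (stereochemical relay with double inversion in place of direct induction), from 9 back to 29: Mitsunobu esterification of 9 with chloroacetic acid inverts C8 and gives the (8S)-allenyl chloroacetate F1. Cycloaddition with 26 under the conditions of step 18, now with the mirror-image steering element, gives the cis-cyclobutanone F2. Peracid oxidation as in step 19 gives the lactone F3. Thiourea removes the chloroacetate to give the (8S)-alcohol F4. A second Mitsunobu reaction, this time with acid 21, inverts C8 to R and delivers 29.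

2. Step 22.
- What may go wrong: the aldehyde may lose its epoxide by enolisation and β-elimination before it cyclises. Intermolecular coupling may compete. The macrocyclic transition state may show poor facial selectivity at C3.
- Fallback (reagent control in place of macrocyclic control), from the C3-epimer mixture of 32 obtained in step 22 back to 32: Dess–Martin oxidation gives the ten-membered enone F5. Corey–Bakshi–Shibata reduction with the (R)-2-methyl-oxazaborolidine and catecholborane at low temperature then returns the 3S alcohol 32. In this reduction the trisubstituted alkenyl group acts as the large substituent.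

3. Step 19.
- What may go wrong: conjugation with the exocyclic alkene may slow peracid addition to the carbonyl group. Oxidation at iodine or epimerisation at C6 could then compete.
- Fallback (temporary removal of the conjugation), from 28 back to 29: conjugate addition of thiophenol gives the saturated β-phenylthio cyclobutanone F6. Excess mCPBA oxidises sulfur to the sulfone and inserts oxygen into the now unconjugated strained ketone to give the sulfonyl lactone F7. DBU eliminates benzenesulfinate and restores the methylene group of 29.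

Further compounds
F1 | step 18 | (2S)-1-{(2R,3R)-2-methyl-3-[2-(triethylsilyloxy)ethyl]oxiran-2-yl}penta-3,4-dien-2-yl chloroacetate | CC[Si](CC)(CC)OCC[C@H]1O[C@]1(C)C[C@H](OC(=O)CCl)C=C=C
F2 | step 18 | cis-cyclobutanone with (8S)-chloroacetate | C=C1C(=O)[C@@H](/C=C(/C)I)[C@H]1[C@@H](OC(=O)CCl)C[C@@]2(C)O[C@@H]2CCO[Si](CC)(CC)CC
F3 | step 18 | cis-lactone with (8S)-chloroacetate | C=C1C(=O)O[C@@H](/C=C(/C)I)[C@H]1[C@@H](OC(=O)CCl)C[C@@]2(C)O[C@@H]2CCO[Si](CC)(CC)CC
F4 | step 18 | cis-lactone with free (8S)-hydroxyl | C=C1C(=O)O[C@@H](/C=C(/C)I)[C@H]1[C@@H](O)C[C@@]2(C)O[C@@H]2CCO[Si](CC)(CC)CC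
F5 | step 22 | ten-membered C3 enone | C=C1C(=O)O[C@H]2/C=C(/C)C(=O)C[C@H]3O[C@]3(C)C[C@@H](OC(=O)/C(=C/C)COC(=O)[C@@H](CC)CO[Si](C)(C)C(C)(C)C)[C@@H]12
F6 | step 19 | β-phenylthio cyclobutanone (C11 unassigned) | c1ccccc1SCC1C(=O)[C@@H](/C=C(/C)I)[C@H]1[C@H](OC(=O)/C(=C/C)COC(=O)[C@@H](CC)CO[Si](C)(C)C(C)(C)C)C[C@@]2(C)O[C@@H]2CCO[Si](CC)(CC)CC
F7 | step 19 | α-(phenylsulfonylmethyl) lactone (C11 unassigned) | O=S(=O)(c1ccccc1)CC1C(=O)O[C@@H](/C=C(/C)I)[C@H]1[C@H](OC(=O)/C(=C/C)COC(=O)[C@@H](CC)CO[Si](C)(C)C(C)(C)C)C[C@@]2(C)O[C@@H]2CCO[Si](CC)(CC)CC
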